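A neighbour flask holds 0.013 M of substrate where this flask holds 0.050 M, and two chemists dispute whether the charge matters to the split between the two end products.

substrate 0.050 M; gas phase 9.8 mM (held); time 6.0 h

    gas phase ⇌ dissolved gas, rate k1*(csat - [dissolved gas]) (k1 = 0.794 /min, csat = 9.8 mM)
    substrate + dissolved gas → target (k2 = 27.5 /M/min)
    dissolved gas + target → over-reacted product (k3 = 80.8 /M/min)
    target → over-reaction product (k4 = 0.100 /min)

- the state of affairs at 6.0 h: stopped, and by what, or still going (all of the substrate has reacted / it is still moving / forward and back rates have come level)
- conversion of substrate at 6.0 h
- amount of over-reacted product at 6.0 h, in percent of the substrate charged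

Write G for dissolved gas, S for substrate, and kT, kS, kQ, kO for the constants of transfer, of substrate with gas, of gas with target, and of target on its own. Target goes one way at kQ·G and the other at kO, so the dispute is about G.

Anna says the flask is saturated, G = csat at any charge. That gives kQ·csat/kO = 7.92, hence 88.8 % over-reacted product.

Ben writes the balance of the gas, whose saturation level csat lies below the substrate charge cA: with no target yet, transfer in equals uptake, kT(csat − G) = kS·S·G. At the charge this gives G₀ = kT·csat/(kT + kS·cA) = 3.59 mM. He may write it so, because G adjusts within 0.461 min while substrate lasts about 10.1 min at that gas level. By this balance, Anna's view asks that kS·cA lie far under kT, and in this flask kS·cA is 1.38 /min against 0.794 /min.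

I side with Ben and carry one number, the selectivity factor σ = kQ·G₀/kO, the rate of target's path to over-reacted product over its other path, with gas at its loaded level: 2.90. The share of over-reacted product is then σ/(1 + σ), so I commit to 74.4 %. With 35.5 substrate lifetimes in 6.0 h, conversion comes to >99.9 %.

The forecast stands on Ben's side too: all of the substrate has reacted, 100 %, and 78 %, higher than my figure. Its ground is a split “which runs from about 0.74 early to about 0.89 late”.

The simulation gives all of the substrate has reacted, conversion 100 % and 78.1 % over-reacted product. The forecast stands, Anna's figure does not, and the one-line balance came 3.7 percentage points short without any stepping. This flask has what σ lacks, a gas level that moves: it reads 0.00970 M at 0.600 h, above G₀. In this flask the end products stand at 3.56 to one at 6.00 h, against σ of 2.90.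

In the neighbour flask, the same balance gives G₀ = 6.76 mM, so σ = 5.46 and a share of 84.5 %. The simulation gives 85.1 %.

(Its constants are invented.)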